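Each pyranone is cut between C3 and C4 (C3''–C4''). A CH2 joined to the carbon that is benzylic to the oxygen-rich ring A is what remains when NH is excised from an ArCH2–NH–CH2 chain. One operation, twofold nitrogen deletion with an anomeric amide, should therefore turn a bis(2-aryl-2,3,4,5-tetrahydro-1,4-benzoxazepine) into the (2S,2''S)-bis-flavan, forming both C3–C4 bonds and contracting both seven-membered rings to pyrans without touching C2 or C2''. The precursor carries two secondary amines, four methyl ethers and one benzyl ether; its stereocentres come from catalytic Henry reactions and invertive Mitsunobu closures. C4 oxidation and BCl3 deprotection finish.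

Key step: step 16

Remark: C2 of each benzoxazepine has the descriptor R but the same spatial arrangement as C2 (S) of the flavans, because CH2N outranks aryl; as the Mitsunobu closures invert, both nitro alcohols are made S with the matching antipode of the Henry ligand.

Abbreviations: SES = 2-(trimethylsilyl)ethylsulfonyl; Q = (2R)-2-[4-(benzyloxy)phenyl]-6,8-dimethoxy-4-SES-2,3,4,5-tetrahydro-1,4-benzoxazepin-7-yl.

Step 1
Reactants: 1 4-hydroxy-3,5-dimethoxybenzaldehyde (syringaldehyde); 2 4-fluorobenzonitrile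
Product: 3 4-(4-formyl-2,6-dimethoxyphenoxy)benzonitrile
Conditions: K2CO3, DMSO, 120 °C
Reagents that add atoms: none
Why: Nucleophilic aromatic substitution (SNAr): the phenoxide of 1 displaces fluoride para to the nitrile, which serves here as a formyl group in waiting so that the route never has to tell two aldehydes apart.

Step 2
Reactants: 3 4-(4-formyl-2,6-dimethoxyphenoxy)benzonitrile
Product: 5 4-(4-hydroxy-2,6-dimethoxyphenoxy)benzonitrile, via aryl formate 4 (not isolated)
Conditions: mCPBA, CH2Cl2, 0 °C → rt; then K2CO3 (cat.), MeOH, rt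
Reagents that add atoms: 3-chloroperoxybenzoic acid (mCPBA), OOC(=O)c1cccc(Cl)c1
Why: Baeyer–Villiger oxidation in its Dakin form: in the Criegee adduct the aryl group, supported by its para-aryloxy donor, migrates to oxygen to give formate 4, which catalytic carbonate in methanol cleaves to the phenol while the nitrile is inert to peracid.

Step 3
Reactants: 5 4-(4-hydroxy-2,6-dimethoxyphenoxy)benzonitrile
Product: 7 4-(3-formyl-4-hydroxy-2,6-dimethoxyphenoxy)benzonitrile, via salicyl alcohol 6 (not isolated)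
Conditions: MgCl2, Et3N, (CH2O)n, MeCN, reflux; aq. HCl work-up
Reagents that add atoms: paraformaldehyde (as formaldehyde), C=O
Why: Magnesium-mediated ortho-formylation (Casnati–Skattebøl reaction): the magnesium phenoxide delivers formaldehyde to the ortho carbon, the salicyl alcohol 6 is oxidised by a second formaldehyde through an Oppenauer-type hydride transfer, and because the two ortho positions of 5 are equivalent only one regioisomer can arise.

Step 4
Reactants: 8 4-(benzyloxy)benzaldehyde
Product: 9 (1S)-1-[4-(benzyloxy)phenyl]-2-nitroethanol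
Conditions: MeNO2 (10 equiv), Cu(OAc)2·H2O (5 mol%), indane-derived bis(oxazoline) ligand (antipode giving the S alcohol), EtOH, rt
Reagents that add atoms: nitromethane, C[N+](=O)[O-]
Why: Copper(II)–bis(oxazoline)-catalysed asymmetric Henry (nitroaldol) reaction: the chiral Lewis acid holds the aldehyde and steers the nitronate to one face, and the ligand antipode is chosen to set the carbinol S, the configuration that the invertive closure of step 8 requires.

Step 5
Reactants: 9 (1S)-1-[4-(benzyloxy)phenyl]-2-nitroethanol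
Product: 10 (1S)-2-amino-1-[4-(benzyloxy)phenyl]ethanol
Conditions: Zn dust, AcOH, EtOH, 0 °C → rt; basic work-up
Reagents that add atoms: none
Why: Zinc–acetic acid reduction of an aliphatic nitro group: the acidic medium rules out retro-Henry cleavage, and neither the benzyl ether nor the carbinol centre is affected.

Step 6
Reactants: 7 4-(3-formyl-4-hydroxy-2,6-dimethoxyphenoxy)benzonitrile; 10 (1S)-2-amino-1-[4-(benzyloxy)phenyl]ethanol
Product: 12 4-{3-[({(2S)-2-[4-(benzyloxy)phenyl]-2-hydroxyethyl}amino)methyl]-4-hydroxy-2,6-dimethoxyphenoxy}benzonitrile, via imine 11 (not isolated)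
Conditions: MeOH/THF, rt; then NaBH4, 0 °C
Reagents that add atoms: none
Why: Stepwise reductive amination: the primary amine condenses with the salicylaldehyde to the hydrogen-bonded imine 11, which NaBH4 reduces to the secondary amine without touching the nitrile and without risk of double alkylation.

Step 7
Reactants: 12 secondary amine from step 6
Product: 13 N-{(2S)-2-[4-(benzyloxy)phenyl]-2-hydroxyethyl}-N-[3-(4-cyanophenoxy)-6-hydroxy-2,4-dimethoxybenzyl]-2-(trimethylsilyl)ethanesulfonamide
Conditions: SES-Cl (1.05 equiv), Et3N, CH2Cl2, −20 → 0 °C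
Reagents that add atoms: 2-(trimethylsilyl)ethanesulfonyl chloride (SES-Cl), C[Si](C)(C)CCS(=O)(=O)Cl
Why: Chemoselective N-sulfonylation: at low temperature one equivalent of the sulfonyl chloride is taken by the secondary amine, far more nucleophilic than the phenol or the alcohol, and SES is chosen because it survives DIBAL-H and zinc and is later removed by fluoride.

Step 8
Reactants: 13 N-SES amino diol from step 7
Product: 14 4-(Q-oxy)benzonitrile, the (2R)-N-SES-benzoxazepine carrying a 4-cyanophenoxy group at C7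
Conditions: PPh3, DIAD, THF (0.02 M), 0 °C → rt
Reagents that add atoms: none
Why: Intramolecular Mitsunobu etherification (7-exo-tet): the phenol (pKa about 10) displaces the oxyphosphonium group with inversion, S to R, while the fully substituted sulfonamide nitrogen cannot form an aziridine, its inductive pull and the cold, dilute medium disfavour ionisation, and both ortho positions next to the benzylic CH2 are blocked against C-alkylation.

Step 9
Reactants: 14 4-(Q-oxy)benzonitrile
Product: 16 4-(Q-oxy)benzaldehyde, via iminoalane 15 (not isolated)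
Conditions: DIBAL-H (1.5 equiv), CH2Cl2, −78 °C; then aq. Rochelle salt
Reagents that add atoms: water (hydrolytic work-up), O
Why: DIBAL-H half-reduction of an aryl nitrile: one hydride adds at −78 °C to give the iminoalane 15, which is stable until aqueous work-up hydrolyses it to the aldehyde, and the sulfonamide and ethers do not react.

Step 10
Reactants: 16 4-(Q-oxy)benzaldehyde
Product: 17 (1S)-1-[4-(Q-oxy)phenyl]-2-nitroethanol
Conditions: MeNO2 (10 equiv), Cu(OAc)2·H2O (10 mol%), same bis(oxazoline) antipode as in step 4, EtOH/THF, rt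
Reagents that add atoms: nitromethane, C[N+](=O)[O-]
Why: Second copper(II)–bis(oxazoline) Henry reaction with the same ligand antipode as in step 4: the catalyst alone sets the new carbinol S, the distant C2 centre exerting no influence, so any leakage should appear as a separable diastereomer.

Step 11
Reactants: 17 (1S)-1-[4-(Q-oxy)phenyl]-2-nitroethanol
Product: 18 (1S)-2-amino-1-[4-(Q-oxy)phenyl]ethanol
Conditions: Zn dust, AcOH, THF/EtOH, 0 °C → rt; basic work-up
Reagents that add atoms: none
Why: Zinc–acetic acid reduction of the aliphatic nitro group as in step 5: sulfonamide, benzyl ether and the benzylic aryl ether at C2 are stable to these mildly acidic conditions.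

Step 12
Reactants: 18 (1S)-2-amino-1-[4-(Q-oxy)phenyl]ethanol; 19 2-hydroxy-4,6-dimethoxybenzaldehyde
Product: 21 (1S)-2-[(2-hydroxy-4,6-dimethoxybenzyl)amino]-1-[4-(Q-oxy)phenyl]ethanol, via imine 20 (not isolated)
Conditions: MeOH/THF, rt; then NaBH4, 0 °C
Reagents that add atoms: none
Why: Stepwise reductive amination as in step 6: imine 20 forms at the only aldehyde present and NaBH4 reduces it to the secondary amine.

Step 13
Reactants: 21 secondary amine from step 12
Product: 22 N-(2-hydroxy-4,6-dimethoxybenzyl)-N-{(2S)-2-hydroxy-2-[4-(Q-oxy)phenyl]ethyl}-2-(trimethylsilyl)ethanesulfonamide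
Conditions: SES-Cl (1.05 equiv), Et3N, CH2Cl2, −20 → 0 °C
Reagents that add atoms: 2-(trimethylsilyl)ethanesulfonyl chloride (SES-Cl), C[Si](C)(C)CCS(=O)(=O)Cl
Why: Chemoselective N-sulfonylation as in step 7: the new secondary amine outcompetes the phenol and the alcohol, and a second SES group lets both nitrogens be freed later in one operation.

Step 14
Reactants: 22 N-SES amino diol from step 13
Product: 23 (2R)-2-[4-(Q-oxy)phenyl]-6,8-dimethoxy-4-SES-2,3,4,5-tetrahydro-1,4-benzoxazepine (bis-N-SES bis-benzoxazepine)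
Conditions: PPh3, DIAD, THF (0.02 M), 0 °C → rt
Reagents that add atoms: none
Why: Intramolecular Mitsunobu etherification (7-exo-tet) as in step 8: the ring-A phenol displaces the activated benzylic oxygen with inversion, S to R, closing the second oxazepine.

Step 15
Reactants: 23 bis-N-SES bis-benzoxazepine
Product: 24 (2R)-2-[4-({(2R)-2-[4-(benzyloxy)phenyl]-6,8-dimethoxy-2,3,4,5-tetrahydro-1,4-benzoxazepin-7-yl}oxy)phenyl]-6,8-dimethoxy-2,3,4,5-tetrahydro-1,4-benzoxazepine (bis-NH bis-benzoxazepine)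
Conditions: CsF (10 equiv), DMF, 95 °C
Reagents that add atoms: none
Why: Fluoride-induced fragmentation of SES sulfonamides: attack at silicon triggers β-elimination of ethene and loss of sulfur dioxide at both nitrogens, freeing the two secondary amines under conditions that leave aryl and benzyl ethers and both stereocentres untouched.

Step 16
Reactants: 24 bis-NH bis-benzoxazepine
Product: 25 (2S)-2-[4-({(2S)-2-[4-(benzyloxy)phenyl]-5,7-dimethoxy-3,4-dihydro-2H-chromen-6-yl}oxy)phenyl]-5,7-dimethoxy-3,4-dihydro-2H-chromene (protected bis-flavan)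
Conditions: N-(benzyloxy)-N-(pivaloyloxy)-4-(trifluoromethyl)benzamide (3 equiv), THF, 45 °C
Reagents that add atoms: none
Why: Each secondary amine attacks the electrophilic nitrogen of the anomeric amide, pivalate leaves, and the N-alkoxy hydrazide so formed expels benzyl 4-(trifluoromethyl)benzoate to give a 1,1-diazene that loses N2. This is the known nitrogen deletion of benzylic secondary amines with an anomeric amide, used here as a ring contraction at two cyclic amines in one molecule. In each ring N2 loss leaves a benzylic radical on the ring-A carbon (future C4 or C4'') and a primary radical at C3 or C3'', still joined through C2, O1 and two ring-A carbons, and recombination of this 1,6-diradical pair closes the six-membered pyran. No stereocentre is made, and C2 and C2'' are never radical centres, so they keep the configuration fixed in steps 8 and 14. The selectivity needed is ring closure over β-scission of the C3 radical with loss of the ring-A aryloxy group (overall, collapse to an o-quinone methide and a styrene); the short tether, the nearly barrierless coupling of the caged pair and the stabilised benzylic partner should favour closure.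

Step 17
Reactants: 25 protected bis-flavan
Product: 27 (2S)-2-[4-({(2S)-2-[4-(benzyloxy)phenyl]-5,7-dimethoxy-4-oxo-3,4-dihydro-2H-chromen-6-yl}oxy)phenyl]-5,7-dimethoxy-2,3-dihydro-4H-chromen-4-one (protected bis-flavanone), via bis(flavan-4-ol) 26 (not isolated)
Conditions: DDQ (5 equiv), CH2Cl2/H2O (10:1), 0 °C → rt
Reagents that add atoms: water, O
Why: DDQ benzylic oxidation of electron-rich arylmethylenes in aqueous medium: hydride abstraction at C4 and C4'' gives cations stabilised by the ortho and para oxygens of each ring A, water captures them, and the carbinols 26 are dehydrogenated again to the aryl ketones, whose deactivated rings resist further oxidation.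

Step 18
Reactants: 27 protected bis-flavanone
Product: 28 7,7''-di-O-methyltetrahydrohinokiflavone
Conditions: BCl3 (8 equiv), pentamethylbenzene (4 equiv), CH2Cl2, −78 → 0 °C; MeOH quench
Reagents that add atoms: none
Why: Boron trichloride ether cleavage: chelation between each C4 carbonyl and the peri methoxy group directs demethylation to O5 and O5'' only, and the benzyl ether is cleaved with pentamethylbenzene as cation scavenger, at temperatures low enough to spare the 7-methoxy groups and the C2 centres.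

Compound list

1 | 4-hydroxy-3,5-dimethoxybenzaldehyde (syringaldehyde) | COc1cc(C=O)cc(OC)c1O | starting material
2 | 4-fluorobenzonitrile | N#Cc1ccc(F)cc1 | starting material
3 | 4-(4-formyl-2,6-dimethoxyphenoxy)benzonitrile | COc1cc(C=O)cc(OC)c1Oc1ccc(C#N)cc1 | intermediate
4 | 4-(4-cyanophenoxy)-3,5-dimethoxyphenyl formate (aryl formate; not isolated) | COc1cc(OC=O)cc(OC)c1Oc1ccc(C#N)cc1 | intermediate
5 | 4-(4-hydroxy-2,6-dimethoxyphenoxy)benzonitrile | COc1cc(O)cc(OC)c1Oc1ccc(C#N)cc1 | intermediate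
6 | 4-[4-hydroxy-3-(hydroxymethyl)-2,6-dimethoxyphenoxy]benzonitrile (salicyl alcohol, present as its magnesium salt; not isolated) | COc1cc(O)c(CO)c(OC)c1Oc1ccc(C#N)cc1 | intermediate
7 | 4-(3-formyl-4-hydroxy-2,6-dimethoxyphenoxy)benzonitrile | COc1cc(O)c(C=O)c(OC)c1Oc1ccc(C#N)cc1 | intermediate
8 | 4-(benzyloxy)benzaldehyde | O=Cc1ccc(OCc2ccccc2)cc1 | starting material
9 | (1S)-1-[4-(benzyloxy)phenyl]-2-nitroethanol | O[C@H](C[N+](=O)[O-])c1ccc(OCc2ccccc2)cc1 | intermediate
10 | (1S)-2-amino-1-[4-(benzyloxy)phenyl]ethanol | NC[C@@H](O)c1ccc(OCc2ccccc2)cc1 | intermediate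
11 | (E)-imine of aldehyde 7 with amine 10 (not isolated) | COc1cc(O)c(/C=N/C[C@@H](O)c2ccc(OCc3ccccc3)cc2)c(OC)c1Oc1ccc(C#N)cc1 | intermediate
12 | 4-{3-[({(2S)-2-[4-(benzyloxy)phenyl]-2-hydroxyethyl}amino)methyl]-4-hydroxy-2,6-dimethoxyphenoxy}benzonitrile | COc1cc(O)c(CNC[C@@H](O)c2ccc(OCc3ccccc3)cc2)c(OC)c1Oc1ccc(C#N)cc1 | intermediate
13 | N-{(2S)-2-[4-(benzyloxy)phenyl]-2-hydroxyethyl}-N-[3-(4-cyanophenoxy)-6-hydroxy-2,4-dimethoxybenzyl]-2-(trimethylsilyl)ethanesulfonamide | COc1cc(O)c(CN(C[C@@H](O)c2ccc(OCc3ccccc3)cc2)S(=O)(=O)CC[Si](C)(C)C)c(OC)c1Oc1ccc(C#N)cc1 | intermediate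
14 | 4-({(2R)-2-[4-(benzyloxy)phenyl]-6,8-dimethoxy-4-[2-(trimethylsilyl)ethylsulfonyl]-2,3,4,5-tetrahydro-1,4-benzoxazepin-7-yl}oxy)benzonitrile | COc1cc2c(c(OC)c1Oc3ccc(C#N)cc3)CN(S(=O)(=O)CC[Si](C)(C)C)C[C@@H](c4ccc(OCc5ccccc5)cc4)O2 | intermediate
15 | N-(diisobutylaluminio)aldimine of aldehyde 16 (iminoalane; not isolated) | COc1cc2c(c(OC)c1Oc3ccc(C=N[Al](CC(C)C)CC(C)C)cc3)CN(S(=O)(=O)CC[Si](C)(C)C)C[C@@H](c4ccc(OCc5ccccc5)cc4)O2 | intermediate
16 | 4-({(2R)-2-[4-(benzyloxy)phenyl]-6,8-dimethoxy-4-[2-(trimethylsilyl)ethylsulfonyl]-2,3,4,5-tetrahydro-1,4-benzoxazepin-7-yl}oxy)benzaldehyde | COc1cc2c(c(OC)c1Oc3ccc(C=O)cc3)CN(S(=O)(=O)CC[Si](C)(C)C)C[C@@H](c4ccc(OCc5ccccc5)cc4)O2 | intermediate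
17 | (1S)-1-[4-(Q-oxy)phenyl]-2-nitroethanol | COc1cc2c(c(OC)c1Oc3ccc([C@H](O)C[N+](=O)[O-])cc3)CN(S(=O)(=O)CC[Si](C)(C)C)C[C@@H](c4ccc(OCc5ccccc5)cc4)O2 | intermediate
18 | (1S)-2-amino-1-[4-(Q-oxy)phenyl]ethanol | COc1cc2c(c(OC)c1Oc3ccc([C@H](O)CN)cc3)CN(S(=O)(=O)CC[Si](C)(C)C)C[C@@H](c4ccc(OCc5ccccc5)cc4)O2 | intermediate
19 | 2-hydroxy-4,6-dimethoxybenzaldehyde | O=Cc1c(O)cc(OC)cc1OC | starting material
20 | (E)-imine of aldehyde 19 with amine 18 (not isolated) | COc1cc2c(c(OC)c1Oc3ccc([C@H](O)C/N=C/c6c(O)cc(OC)cc6OC)cc3)CN(S(=O)(=O)CC[Si](C)(C)C)C[C@@H](c4ccc(OCc5ccccc5)cc4)O2 | intermediate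
21 | (1S)-2-[(2-hydroxy-4,6-dimethoxybenzyl)amino]-1-[4-(Q-oxy)phenyl]ethanol | COc1cc2c(c(OC)c1Oc3ccc([C@H](O)CNCc6c(O)cc(OC)cc6OC)cc3)CN(S(=O)(=O)CC[Si](C)(C)C)C[C@@H](c4ccc(OCc5ccccc5)cc4)O2 | intermediate
22 | N-(2-hydroxy-4,6-dimethoxybenzyl)-N-{(2S)-2-hydroxy-2-[4-(Q-oxy)phenyl]ethyl}-2-(trimethylsilyl)ethanesulfonamide | COc1cc2c(c(OC)c1Oc3ccc([C@H](O)CN(Cc6c(O)cc(OC)cc6OC)S(=O)(=O)CC[Si](C)(C)C)cc3)CN(S(=O)(=O)CC[Si](C)(C)C)C[C@@H](c4ccc(OCc5ccccc5)cc4)O2 | intermediate
23 | (2R)-2-[4-(Q-oxy)phenyl]-6,8-dimethoxy-4-[2-(trimethylsilyl)ethylsulfonyl]-2,3,4,5-tetrahydro-1,4-benzoxazepine | COc1cc(OC)c2c(c1)O[C@H](c1ccc(Oc3c(OC)cc4c(c3OC)CN(S(=O)(=O)CC[Si](C)(C)C)C[C@@H](c3ccc(OCc5ccccc5)cc3)O4)cc1)CN(S(=O)(=O)CC[Si](C)(C)C)C2 | intermediate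
24 | (2R)-2-[4-({(2R)-2-[4-(benzyloxy)phenyl]-6,8-dimethoxy-2,3,4,5-tetrahydro-1,4-benzoxazepin-7-yl}oxy)phenyl]-6,8-dimethoxy-2,3,4,5-tetrahydro-1,4-benzoxazepine | COc1cc(OC)c2c(c1)O[C@H](c1ccc(Oc3c(OC)cc4c(c3OC)CNC[C@@H](c3ccc(OCc5ccccc5)cc3)O4)cc1)CNC2 | intermediate
25 | (2S)-2-[4-({(2S)-2-[4-(benzyloxy)phenyl]-5,7-dimethoxy-3,4-dihydro-2H-chromen-6-yl}oxy)phenyl]-5,7-dimethoxy-3,4-dihydro-2H-chromene | COc1cc(OC)c2c(c1)O[C@H](c1ccc(Oc3c(OC)cc4c(c3OC)CC[C@@H](c3ccc(OCc5ccccc5)cc3)O4)cc1)CC2 | intermediate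
26 | 4,4''-diol of 25, bis(flavan-4-ol), C4 epimers (not isolated) | COc1cc(OC)c2c(c1)O[C@H](c1ccc(Oc3c(OC)cc4c(c3OC)C(O)C[C@@H](c3ccc(OCc5ccccc5)cc3)O4)cc1)CC2O | intermediate
27 | (2S)-2-[4-({(2S)-2-[4-(benzyloxy)phenyl]-5,7-dimethoxy-4-oxo-3,4-dihydro-2H-chromen-6-yl}oxy)phenyl]-5,7-dimethoxy-2,3-dihydro-4H-chromen-4-one | COc1cc(OC)c2c(c1)O[C@H](c1ccc(Oc3c(OC)cc4c(c3OC)C(=O)C[C@@H](c3ccc(OCc5ccccc5)cc3)O4)cc1)CC2=O | intermediate
28 | 7,7''-di-O-methyltetrahydrohinokiflavone, (2S)-5-hydroxy-2-[4-({(2S)-5-hydroxy-2-(4-hydroxyphenyl)-7-methoxy-4-oxo-3,4-dihydro-2H-chromen-6-yl}oxy)phenyl]-7-methoxy-2,3-dihydro-4H-chromen-4-one | COc1cc(O)c2c(c1)O[C@H](c1ccc(Oc3c(OC)cc4c(c3O)C(=O)C[C@@H](c3ccc(O)cc3)O4)cc1)CC2=O | target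

Total step count: 18. Longest linear sequence: 16 steps (steps 1–3 and 6–18; steps 4 and 5 form the side branch to 10).

Steps most likely to fail

Step 16. After N2 loss the C3 radical may fragment by β-scission of the C2–O1 bond faster than it couples with the benzylic radical, which would open the ring or, after recombination of the fragments, erode C2. Nitrogen transfer may also stall at one of the two amines and leave half-contracted material. The fallback separates nitrogen transfer from N2 loss so that the diazene can be generated cold. From 24, N-nitrosation (t-BuONO, CH2Cl2, rt) should give the bis(N-nitrosamine) F1. Reduction (LiAlH4, THF, 0 °C) should give the bis(N-aminobenzoxazepine) F2. Oxidation of the 1,1-disubstituted hydrazines (yellow HgO, CH2Cl2/EtOH, 0 °C, high dilution) should give the same diazenes at a temperature where coupling of the caged pair is favoured over fragmentation. The route is rejoined at 25.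

Step 17. The C4 cation may lose a proton to a flav-3-ene that DDQ takes on to a flavylium ion, or excess oxidant may abstract hydride at C2 next to the alkoxy-substituted B ring. The fallback stops after one hydride abstraction per ring and oxidises the alcohol with a different reagent. From 25, DDQ (2.2 equiv) in CH2Cl2/AcOH at 0 °C should give the bis(4-acetoxyflavan) F3, since the acetate resists a second abstraction. K2CO3 in MeOH should then release the bis(flavan-4-ol) 26, here isolated, and Dess–Martin periodinane (NaHCO3, CH2Cl2) should oxidise it to 27, where the route is rejoined.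

Step 14 (the same hazard applies to step 8). The activated, para-oxygenated benzylic alcohol may ionise before the phenol attacks, which would cost configurational purity; elimination to an enesulfonamide or slow seven-membered closure are further losses. The fallback forms the aryl C–O bond instead, so the carbinol C–O bond is never broken. From 16, the Henry reaction with the other ligand antipode should give the (1R)-nitro alcohol F4, and Zn/AcOH the (1R)-amino alcohol F5. Reductive amination (NaBH(OAc)3, DCE) with commercial 2-bromo-4,6-dimethoxybenzaldehyde (O=Cc1c(Br)cc(OC)cc1OC) should give the secondary amine F6, and SES-Cl/Et3N the sulfonamide F7. Palladium-catalysed intramolecular aryl etherification (Pd(OAc)2, t-BuXPhos, Cs2CO3, toluene, 90 °C; CuI/1,10-phenanthroline as alternative) should then close the ring with retention, R to R, and rejoin the route at 23.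

Further compounds

F1 | step 16 | 4,4''-dinitroso derivative of 24, bis(N-nitrosamine) | COc1cc(OC)c2c(c1)O[C@H](c1ccc(Oc3c(OC)cc4c(c3OC)CN(N=O)C[C@@H](c3ccc(OCc5ccccc5)cc3)O4)cc1)CN(N=O)C2
F2 | step 16 | 4,4''-diamino derivative of 24, bis(N-aminobenzoxazepine) | COc1cc(OC)c2c(c1)O[C@H](c1ccc(Oc3c(OC)cc4c(c3OC)CN(N)C[C@@H](c3ccc(OCc5ccccc5)cc3)O4)cc1)CN(N)C2
F3 | step 17 | 4,4''-diacetoxy derivative of 25, bis(4-acetoxyflavan), C4 epimers | COc1cc(OC)c2c(c1)O[C@H](c1ccc(Oc3c(OC)cc4c(c3OC)C(OC(C)=O)C[C@@H](c3ccc(OCc5ccccc5)cc3)O4)cc1)CC2OC(C)=O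
F4 | step 14 | (1R)-1-[4-(Q-oxy)phenyl]-2-nitroethanol | COc1cc2c(c(OC)c1Oc3ccc([C@@H](O)C[N+](=O)[O-])cc3)CN(S(=O)(=O)CC[Si](C)(C)C)C[C@@H](c4ccc(OCc5ccccc5)cc4)O2
F5 | step 14 | (1R)-2-amino-1-[4-(Q-oxy)phenyl]ethanol | COc1cc2c(c(OC)c1Oc3ccc([C@@H](O)CN)cc3)CN(S(=O)(=O)CC[Si](C)(C)C)C[C@@H](c4ccc(OCc5ccccc5)cc4)O2
F6 | step 14 | (1R)-2-[(2-bromo-4,6-dimethoxybenzyl)amino]-1-[4-(Q-oxy)phenyl]ethanol | COc1cc2c(c(OC)c1Oc3ccc([C@@H](O)CNCc6c(Br)cc(OC)cc6OC)cc3)CN(S(=O)(=O)CC[Si](C)(C)C)C[C@@H](c4ccc(OCc5ccccc5)cc4)O2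
F7 | step 14 | N-(2-bromo-4,6-dimethoxybenzyl)-N-{(2R)-2-hydroxy-2-[4-(Q-oxy)phenyl]ethyl}-2-(trimethylsilyl)ethanesulfonamide | COc1cc2c(c(OC)c1Oc3ccc([C@@H](O)CN(Cc6c(Br)cc(OC)cc6OC)S(=O)(=O)CC[Si](C)(C)C)cc3)CN(S(=O)(=O)CC[Si](C)(C)C)C[C@@H](c4ccc(OCc5ccccc5)cc4)O2
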